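**Plan** (chroman numbering: O1, C2, C3, C4, C4a, C5–C8, C8a; ring A = benzo ring, ring B = 2-aryl ring)
1. Cuts: first the bond from C4 to the acylphloroglucinol ring (C4 cation of a flavan-4-ol plus the free arene), then the acyl–arene bond of the phloroglucinol ketone; at the flavone oxidation level the pyran ring is cut at C2–C3 and at O1–C8a, leaving a ring A acetophenone with fluorine on C8a and a ring B acid chloride.
2. Forward: the ring A ketone and the ring B acid chloride are joined and the pyranone ring closed in one flask (flavone); hydrogenation gives the flavan-4-ol; the acylphloroglucinol ring is attached at C4; two benzyl ethers are removed last.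
3. Enabling feature: C4 stands between C3 and C4a, so a C4 carbonyl is ortho to C8a and para to O7 of ring A; it acidifies C3–H and activates a fluorine on C8a, so the C=O of the acid chloride can be laid across C3 and C8a. The same carbon later becomes the cation that takes the third arene.
4. Stereochemistry: C2 (R) comes from catalyst-controlled hydrogenation of the flavone C2=C3 bond; C4 (S) comes from substrate control, the arene adding to the C4 cation trans to the 2-aryl group.
5. Protecting groups: benzyl ethers on O7 and O4′ only.

Key step: step 2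

Assumption: the (S,S) hand of the SINpEt carbene ligand is taken to deliver hydrogen to the face of C2 that gives 2R; if the sense is the opposite, the (R,R) ligand is used and nothing else changes.
Assumption: 9-phenylnonanoic acid is taken as a catalogue compound.

**Step 1**
Reactants: 1 1-(2-fluoro-4-hydroxyphenyl)ethan-1-one; 2 benzyl bromide
Product: 3 1-[4-(benzyloxy)-2-fluorophenyl]ethan-1-one
Conditions: K2CO3 (1.5 equiv), DMF, 50 °C
Reagents that add atoms: none
Why: Williamson etherification, in which the phenoxide (acidified by the para acetyl group) is alkylated by benzyl bromide in an SN2 reaction while the aryl fluoride is inert to phenoxide and carbonate at this temperature; no stereocenter is involved.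

**Step 2**
Reactants: 3 1-[4-(benzyloxy)-2-fluorophenyl]ethan-1-one; 4 4-(benzyloxy)benzoyl chloride
Product: 6 7-(benzyloxy)-2-[4-(benzyloxy)phenyl]-4H-chromen-4-one, via fluoro diketone lithium enolate 5 (not isolated)
Conditions: LiN(SiMe3)2 (2.2 equiv), THF, −78 °C; 4 (1.05 equiv), −78 → 0 °C; then DMSO added, THF distilled off, 110 °C
Reagents that add atoms: none
Why: LiN(SiMe3)2 gives the lithium enolate of 3 at C3, which is C-acylated by 4 (Claisen-type acylation, C2–C3 formed), and the diketone is deprotonated at once by the second equivalent of base to the enolate 5, so that no second acylation occurs. On heating in DMSO the enolate oxygen on C2 adds to C8a, which carries fluorine and is ortho to the C4 carbonyl, to give an anionic σ-adduct that expels fluoride (addition–elimination at the arene, O1–C8a formed); the closest known reaction type is the base-mediated cyclisation of 1-(2-fluoroaryl)-1,3-diketones to chromones. The pyranone ring closes in the 6-exo-trig mode with respect to the C8a=C8 bond of ring A. No stereocenter is formed, since C2 and C3 are sp2 in 6; C2 is set in step 3. The step needs C- over O-acylation, which the lithium enolate with an acid chloride at low temperature should secure (any enol ester is itself an acyl donor to remaining enolate), and O- over C-attack in the ring closure, which is secured because attack by C3 on C8a would give a four-membered ring. Fluorine on C8a is the only leaving group that the carbonyl activates, so the substrate fixes the regiochemistry of ring A.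

**Step 3**
Reactants: 6 7-(benzyloxy)-2-[4-(benzyloxy)phenyl]-4H-chromen-4-one
Product: 8 (2R,4R)-7-(benzyloxy)-2-[4-(benzyloxy)phenyl]chroman-4-ol, via (2R)-flavanone 7 (not isolated)
Conditions: H2 (100 bar), [Ru(cod)(2-methylallyl)2] (5 mol %), (S,S)-SINpEt·HBF4 (10 mol %), KOtBu (15 mol %), toluene, 40 °C, until 7 is consumed
Reagents that add atoms: none
Why: asymmetric hydrogenation of the flavone C2=C3 bond with a chiral ruthenium N-heterocyclic carbene catalyst, a known reaction type for flavones and chromones, sets C2 by catalyst-controlled delivery of hydrogen to one face of the planar pyranone (2R with the ligand hand assumed above), and the same catalyst should reduce the ketone of 7 from the face anti to the pseudo-equatorial 2-aryl group to the cis alcohol, whose C4 configuration (either epimer serves) is erased in step 5; benzyl ethers are not cleaved by ruthenium hydrides.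

**Step 4**
Reactants: 9 benzene-1,3,5-triol (phloroglucinol); 10 9-phenylnonanoic acid
Product: 11 9-phenyl-1-(2,4,6-trihydroxyphenyl)nonan-1-one
Conditions: BF3·OEt2 (solvent), 9 (1.5 equiv), 85 °C; then aqueous NaOAc
Reagents that add atoms: none
Why: Friedel–Crafts C-acylation of the very electron-rich triol by the boron-activated acid, a known route from free carboxylic acids to acylphloroglucinols; the three ring positions are equivalent, the chelated ketone deactivates the ring towards a second acylation, and no stereocenter is involved.

**Step 5**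
Reactants: 8 (2R,4R)-7-(benzyloxy)-2-[4-(benzyloxy)phenyl]chroman-4-ol; 11 9-phenyl-1-(2,4,6-trihydroxyphenyl)nonan-1-one
Product: 12 1-{3-[(2R,4S)-7-(benzyloxy)-2-[4-(benzyloxy)phenyl]chroman-4-yl]-2,4,6-trihydroxyphenyl}-9-phenylnonan-1-one
Conditions: Sc(OTf)3 (10 mol %), 11 (3 equiv), MeCN/CH2Cl2, −20 → 0 °C
Reagents that add atoms: none
Why: Friedel–Crafts alkylation in which Sc(OTf)3 ionises the C4 hydroxyl to a benzylic cation stabilised through C4a by the para 7-benzyloxy group, and one of the two equivalent free ring carbons of 11 adds pseudo-axially to the half-chair cation whose 2-aryl group is pseudo-equatorial, which should put the new aryl group trans to the 2-aryl group (4S), as is usual for acid-mediated arylation of flavan-4-ols; excess 11 suppresses a second alkylation.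

**Step 6**
Reactants: 12 1-{3-[(2R,4S)-7-(benzyloxy)-2-[4-(benzyloxy)phenyl]chroman-4-yl]-2,4,6-trihydroxyphenyl}-9-phenylnonan-1-one
Product: 13 1-{2,4,6-trihydroxy-3-[(2R,4S)-7-hydroxy-2-(4-hydroxyphenyl)chroman-4-yl]phenyl}-9-phenylnonan-1-one (target)
Conditions: H2 (1 atm), Pd/C (10 %), EtOAc/MeOH, rt
Reagents that add atoms: none
Why: hydrogenolysis of the two benzyl aryl ethers over palladium; at 1 atm and room temperature the hydrogen-bonded aryl ketone, the O1–C2 benzylic ether of the pyran ring and the C4–aryl bonds are expected to survive if the reaction is stopped after uptake of two equivalents, and no stereocenter is touched.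

**Compound list**
1 | 1-(2-fluoro-4-hydroxyphenyl)ethan-1-one | CC(=O)c1ccc(O)cc1F | starting material
2 | benzyl bromide | BrCc1ccccc1 | starting material
3 | 1-[4-(benzyloxy)-2-fluorophenyl]ethan-1-one | CC(=O)c1ccc(OCc2ccccc2)cc1F | intermediate
4 | 4-(benzyloxy)benzoyl chloride | O=C(Cl)c1ccc(OCc2ccccc2)cc1 | starting material
5 | 1-[4-(benzyloxy)-2-fluorophenyl]-3-[4-(benzyloxy)phenyl]propane-1,3-dione (held in the flask as its lithium enolate) | O=C(CC(=O)c1ccc(OCc2ccccc2)cc1)c1ccc(OCc2ccccc2)cc1F | intermediate
6 | 7-(benzyloxy)-2-[4-(benzyloxy)phenyl]-4H-chromen-4-one | O=c1cc(-c2ccc(OCc3ccccc3)cc2)oc2cc(OCc3ccccc3)ccc12 | intermediate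
7 | (2R)-7-(benzyloxy)-2-[4-(benzyloxy)phenyl]chroman-4-one | O=C1C[C@H](c2ccc(OCc3ccccc3)cc2)Oc2cc(OCc3ccccc3)ccc12 | intermediate
8 | (2R,4R)-7-(benzyloxy)-2-[4-(benzyloxy)phenyl]chroman-4-ol | O[C@@H]1C[C@H](c2ccc(OCc3ccccc3)cc2)Oc2cc(OCc3ccccc3)ccc21 | intermediate
9 | benzene-1,3,5-triol (phloroglucinol) | Oc1cc(O)cc(O)c1 | starting material
10 | 9-phenylnonanoic acid | OC(=O)CCCCCCCCc1ccccc1 | starting material
11 | 9-phenyl-1-(2,4,6-trihydroxyphenyl)nonan-1-one | O=C(CCCCCCCCc1ccccc1)c1c(O)cc(O)cc1O | intermediate
12 | 1-{3-[(2R,4S)-7-(benzyloxy)-2-[4-(benzyloxy)phenyl]chroman-4-yl]-2,4,6-trihydroxyphenyl}-9-phenylnonan-1-one | O=C(CCCCCCCCc1ccccc1)c1c(O)cc(O)c([C@H]2C[C@H](c3ccc(OCc4ccccc4)cc3)Oc3cc(OCc4ccccc4)ccc32)c1O | intermediate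
13 | 1-{2,4,6-trihydroxy-3-[(2R,4S)-7-hydroxy-2-(4-hydroxyphenyl)chroman-4-yl]phenyl}-9-phenylnonan-1-one | O=C(CCCCCCCCc1ccccc1)c1c(O)cc(O)c([C@H]2C[C@H](c3ccc(O)cc3)Oc3cc(O)ccc32)c1O | target

Total step count: 6. Longest linear sequence: 5 (steps 1, 2, 3, 5, 6); step 4 is a one-step side branch.

**Steps most likely to fail**

Step 2. The ring closure may stall after the acylation, because the lithium-chelated diketonate is a weak oxygen nucleophile and the para benzyloxy group weakens the carbonyl as an activator for fluoride displacement. O-acylation, or attack of the amide base on the acid chloride, would lower the yield further. The fallback sets out from 3 and returns at 6. Fluoride is displaced first by a hydroxide equivalent (acetohydroxamic acid, K2CO3, DMSO, 80 °C) to give 1-[4-(benzyloxy)-2-hydroxyphenyl]ethan-1-one F1. Claisen–Schmidt condensation with 4-(benzyloxy)benzaldehyde (KOH, EtOH, rt) then gives (E)-1-[4-(benzyloxy)-2-hydroxyphenyl]-3-[4-(benzyloxy)phenyl]prop-2-en-1-one F2, and oxidative cyclisation (I2 cat., DMSO, 130 °C) gives 6. Here O1 is placed on ring A first and the pyranone closes at O1–C2.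

Step 3. Enantiomeric purity may erode through base-mediated opening of the intermediate flavanone to the chalcone and re-closure; face selectivity may be incomplete, or arene rings may be hydrogenated at high pressure. The fallback sets out from 6 and returns at 8. Conjugate reduction with LiBH(s-Bu)3 (THF, −78 °C, AcOH quench) gives racemic 7-(benzyloxy)-2-[4-(benzyloxy)phenyl]chroman-4-one F3. Kinetic resolution by transfer hydrogenation with RuCl(p-cymene)[(R,R)-TsDPEN] in HCO2H/Et3N should then reduce the 2R enantiomer to 8: this ligand hand delivers hydride to the carbonyl face that gives 4R, which is the face anti to the 2-aryl group only in the 2R ketone. The slow-reacting (2S)-7-(benzyloxy)-2-[4-(benzyloxy)phenyl]chroman-4-one F4 is left behind, and can be racemised with base through the chalcone and resubmitted.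

Step 5. Facial selectivity at the C4 cation may be poor (cis isomer), the remaining free ring position of the acylphloroglucinol may be alkylated a second time, or acid may open the O1–C2 bond with loss of the C2 configuration. The fallback sets out from 8 and returns at 13; it changes the nucleophile and puts the acyl group on last. Under the same acid catalysis 8 is coupled with 1,3,5-tris(benzyloxy)benzene, whose three positions are equivalent and whose bulk should favour trans addition, to give (2R,4S)-7-(benzyloxy)-2-[4-(benzyloxy)phenyl]-4-[2,4,6-tris(benzyloxy)phenyl]chromane F5. Friedel–Crafts acylation of one of its two equivalent free ring positions with 10 and trifluoroacetic anhydride gives 1-{2,4,6-tris(benzyloxy)-3-[(2R,4S)-7-(benzyloxy)-2-[4-(benzyloxy)phenyl]chroman-4-yl]phenyl}-9-phenylnonan-1-one F6. Hydrogenolysis of the five benzyl ethers (H2, Pd/C) gives 13.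

**Further compounds**
F1 | step 2 | 1-[4-(benzyloxy)-2-hydroxyphenyl]ethan-1-one | CC(=O)c1ccc(OCc2ccccc2)cc1O
F2 | step 2 | (E)-1-[4-(benzyloxy)-2-hydroxyphenyl]-3-[4-(benzyloxy)phenyl]prop-2-en-1-one | O=C(/C=C/c1ccc(OCc2ccccc2)cc1)c1ccc(OCc2ccccc2)cc1O
F3 | step 3 | rac-7-(benzyloxy)-2-[4-(benzyloxy)phenyl]chroman-4-one | O=C1CC(c2ccc(OCc3ccccc3)cc2)Oc2cc(OCc3ccccc3)ccc12
F4 | step 3 | (2S)-7-(benzyloxy)-2-[4-(benzyloxy)phenyl]chroman-4-one | O=C1C[C@@H](c2ccc(OCc3ccccc3)cc2)Oc2cc(OCc3ccccc3)ccc12
F5 | step 5 | (2R,4S)-7-(benzyloxy)-2-[4-(benzyloxy)phenyl]-4-[2,4,6-tris(benzyloxy)phenyl]chromane | c1(OCc2ccccc2)cc(OCc2ccccc2)c([C@H]2C[C@H](c3ccc(OCc4ccccc4)cc3)Oc3cc(OCc4ccccc4)ccc32)c(OCc2ccccc2)c1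
F6 | step 5 | 1-{2,4,6-tris(benzyloxy)-3-[(2R,4S)-7-(benzyloxy)-2-[4-(benzyloxy)phenyl]chroman-4-yl]phenyl}-9-phenylnonan-1-one | O=C(CCCCCCCCc1ccccc1)c1c(OCc2ccccc2)cc(OCc2ccccc2)c([C@H]2C[C@H](c3ccc(OCc4ccccc4)cc3)Oc3cc(OCc4ccccc4)ccc32)c1OCc1ccccc1
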